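**Early times.** Early in these runs the left-handed product climbs steadily, so you want its slope before you pick a flask.

common to all: left-handed substrate 0.25 M; right-handed substrate 0.25 M
- larch: partner 0.20 M; free catalyst 9.8 mM; temperature −26 °C; run made earlier
- alder: partner 0.45 M; free catalyst 9.8 mM; temperature 4 °C; run made earlier
- birch: partner 0.30 M; free catalyst 19 mM; temperature −26 °C; run made earlier
- epsilon: partner 0.300 M; free catalyst 40 mM; temperature 15 °C; time 50 min
- gamma: partner 0.300 M; free catalyst 9.8 mM; temperature 0 °C; time 50 min
- eta: partner 0.300 M; free catalyst 40 mM; temperature −40 °C; time 50 min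
- theta: partner 0.500 M; free catalyst 9.8 mM; temperature 0 °C; time 50 min
- zeta: partner 0.500 M; free catalyst 9.8 mM; temperature −15 °C; time 50 min

| run | time / min | left-handed product / % |
|---|---|---|
| larch | 10.0 | 0.7 |
| larch | 15.0 | 1.9 |
| larch | 20.0 | 4.7 |
| larch | 40.0 | 6.3 |
| larch | 50.0 | 9.2 |
| larch | 90.0 | 11.6 |
| larch | 150 | 20.6 |
| alder | 2.00 | 5.1 |
| alder | 5.00 | 11.4 |
| alder | 10.0 | 17.7 |
| alder | 15.0 | 23.1 |
| alder | 20.0 | 28.0 |
| alder | 30.0 | 32.3 |
| alder | 40.0 | 36.8 |
| birch | 30.0 | 14.7 |
| birch | 50.0 | 21.4 |
| birch | 80.0 | 28.8 |
| birch | 120 | 35.1 |
| birch | 150 | 39.1 |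

(readings scatter by 1 percentage point)

- the flasks by amount of left-handed product, in percent of the left-handed substrate and right-handed substrate together charged, highest first, at 50 min (epsilon / gamma / eta / theta / zeta)
- the same order at 5.0 min (epsilon / gamma / eta / theta / zeta)
- the amount of left-handed product, in percent of the left-handed substrate and right-handed substrate together charged of the flask you put first, at 50 min
- the amount of left-handed product, in percent of the left-handed substrate and right-handed substrate together charged of the flask you put last, at 50 min

- free catalyst is single-handed; left-handed substrate and right-handed substrate are mirror images of each other, charged as a racemate, each of them at the stated concentration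
- the earlier runs were read with a standard deviation of 1 percentage point

**The rule.** Your rule of thumb: at one temperature, early yield follows the dose. Eta's dose at 50 min is 6.12, meaning free catalyst charged times partner charged times time, counted in units of the larch reading at 50.0 min. Test it on birch at 30.0 min, dose 1.74. Larch's 9.2% scales to 16.0%, and birch read 14.7%. That is 1.4 points apart, against a scatter of 1 point.

**Powers of ten.** Alder at 5.00 min has dose 0.225 and read 11.4%. So, on the dose rule, these two scattered readings put the slope gained by warming from −26 °C to 4 °C at a factor of about 5.51, or 0.741 in powers of ten. Spread that logarithm evenly over temperature. At 5.0 min the lines then give theta 10.1%, gamma 6.05%, zeta 4.30% and eta 2.54%.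

**The border.** The ceiling is the left-handed share of the charge, 50.0%. Hold each line against it. Alder's line at 10.0 min is 22.8%, a ratio to the ceiling of 0.456, and the reading reached 0.776 of that line. At 40.0 min the ratio is 1.82 and the reading reached 0.404. So I take a ratio near 0.456 as the border of the line, and there the reading already falls short of it. Epsilon's line at 5.0 min is 58.0%, above the ceiling, so I take it as first place and not as an amount. At 50 min eta's line is 25.4%, and alder's shortfall brings it to about 19.7%. Gamma's line then stands at 60.5% and zeta's at 43.0%, both past the border, so I leave that pair unranked. Partner per left-handed substrate is 1.20 in gamma and 2.00 in zeta.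

**The result.** The forecast gave epsilon > theta > gamma > zeta > eta at 50 min and epsilon > theta > gamma > zeta > eta at 5.0 min, with 43% and 19% at the ends, noting “Gamma versus zeta is close”. The flasks gave epsilon > theta > gamma > zeta > eta at 5.0 min and epsilon > theta > zeta > gamma > eta at 50 min, with epsilon at 45.0% and eta at 11.3%, under my 19.7%.

    free catalyst + left-handed substrate ⇌ catalyst intermediate A (K = 62.0 /M, k = 7.50 /M/s, Ea = 49.0 kJ/mol, ΔH = −76.0 kJ/mol)
    free catalyst + right-handed substrate ⇌ catalyst intermediate B (K = 38.0 /M, k = 1.20 /M/s, Ea = 42.0 kJ/mol, ΔH = −11.0 kJ/mol)
    partner + catalyst intermediate A → free catalyst + left-handed product (k = 0.0820 /M/s, Ea = 47.0 kJ/mol)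
    partner + catalyst intermediate B → free catalyst + right-handed product (k = 0.00240 /M/s, Ea = 59.0 kJ/mol)
    partner ⇌ dormant form (K = 0.750, k = 6.20 × 10⁻⁴ /s, Ea = 88.0 kJ/mol, ΔH = −29.0 kJ/mol)
    free catalyst → spent catalyst (k = 1.30 × 10⁻⁶ /s, Ea = 90.0 kJ/mol)
    (constants at 0 °C)

**One neighbour.** Take eta with 0.068 M of free catalyst, all else held. Its dose is 10.4, so eta's own 11.3% scales to 19.2%. That neighbour flask gave 17.5%, with 46% of its left-handed substrate and 70% of its partner still there, unbound.

The readings are simulated with constants of no real substance; the scatter is artificial.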